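## Retrosynthetic overview
1. Target ⇒ Z-cyclodecene (C1=C10) by a reagent-controlled Shi epoxidation, which forms the last oxirane and sets C1 and C10.
2. Z-cyclodecene ⇒ acyclic epoxy diester diene by ring-closing metathesis at C1=C10, the only carbocycle-forming step.
3. C4–C5 oxirane ⇒ C6-hydroxyl-directed threo epoxidation. C6 carbinol plus C8 angelate ⇒ β-hydroxy enone by a new Evans–Tishchenko angeloylation with angelaldehyde.
4. β-Hydroxy enone ⇒ C1–C5 alkenyllithium (Negishi carboalumination) + C6–C10 Weinreb amide (Evans syn aldol sets C7 and C8).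
5. Ring order: C4–C5 oxirane, then the ten-membered carbocycle, then the C1–C10 oxirane.

Assumption: the SMILES is read literally, i.e. (1R,4S,5S,6R,7R,8S,10S) in germacrane numbering, with a trans C4–C5 oxirane and a cis C1–C10 oxirane (C2 and C9 on the same side); the labels C1–C15 below follow that numbering.

## Route

Step 1
Reactants: 1 3-methylbut-3-en-1-ol
Product: 2 3-methylbut-3-enal
Conditions: Dess–Martin periodinane (1.2 equiv), CH2Cl2, 0 °C to rt; used at once as a CH2Cl2 solution
Reagents that add atoms: none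
Why: The Dess–Martin oxidation is fast and base-free, so the β,γ-unsaturated aldehyde forms without migration of the double bond into conjugation; no stereocentre is involved.

Step 2
Reactants: 3 (4R)-4-benzyl-3-(3-methylbutanoyl)-1,3-oxazolidin-2-one; 2 3-methylbut-3-enal
Product: 6 (4R)-4-benzyl-3-[(2R,3S)-3-hydroxy-5-methyl-2-(propan-2-yl)hex-5-enoyl]-1,3-oxazolidin-2-one, via dibutylboron Z-enolate 4 (not isolated), via dibutylboron aldolate 5 (not isolated)
Conditions: Bu2BOTf, Et3N, CH2Cl2, −78 to 0 °C; then 2, −78 to 0 °C; then pH 7 buffer, MeOH, 30% H2O2, 0 °C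
Reagents that add atoms: none
Why: In the Evans syn aldol reaction the Z-boron enolate reacts through a closed Zimmerman–Traxler chair whose face is fixed by the (R)-benzyl auxiliary, which sets C7 (R) and C8 (S) in the required 7,8-syn relationship.

Step 3
Reactants: 6 (4R)-4-benzyl-3-[(2R,3S)-3-hydroxy-5-methyl-2-(propan-2-yl)hex-5-enoyl]-1,3-oxazolidin-2-one
Product: 7 (2R,3S)-3-hydroxy-N-methoxy-N,5-dimethyl-2-(propan-2-yl)hex-5-enamide
Conditions: MeONHMe·HCl, Me3Al, CH2Cl2, −10 °C to rt
Reagents that add atoms: N,O-dimethylhydroxylamine hydrochloride, CNOC.Cl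
Why: Weinreb transamidation with the aluminium amide is assisted by the free β-hydroxyl group and removes the auxiliary without touching C7 or C8.

Step 4
Reactants: 8 hex-1-en-5-yne
Product: 10 (1E)-1-iodo-2-methylhexa-1,5-diene, via E-alkenyl(dimethyl)alane 9 (not isolated)
Conditions: Me3Al, Cp2ZrCl2 (0.25 equiv), CH2Cl2, 0 °C to rt; then I2, THF, −30 °C
Reagents that add atoms: trimethylaluminium, C[Al](C)C; iodine, II
Why: Negishi carboalumination adds methyl and aluminium syn and regioselectively across the terminal alkyne (much faster than across the alkene), and iodinolysis with retention fixes the E geometry of the future C4=C5 bond.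

Step 5
Reactants: 7 (2R,3S)-3-hydroxy-N-methoxy-N,5-dimethyl-2-(propan-2-yl)hex-5-enamide; 10 (1E)-1-iodo-2-methylhexa-1,5-diene
Product: 13 (4S,5R,7E)-4-hydroxy-2,8-dimethyl-5-(propan-2-yl)dodeca-1,7,11-trien-6-one, via E-alkenyllithium 11 (not isolated), via chloromagnesium alkoxide 12 (not isolated)
Conditions: 10 (1.6 equiv), t-BuLi (3.2 equiv), Et2O, −78 °C; separately 7, i-PrMgCl (1.05 equiv), THF, −20 °C; combine, −78 to −20 °C; aqueous work-up
Reagents that add atoms: none
Why: In this Weinreb ketone synthesis the lithium–iodine exchange keeps the olefin geometry, the chelated tetrahedral adduct prevents over-addition, and the magnesium alkoxide masks the C8 hydroxyl at a temperature where retro-aldol cleavage and C7 epimerisation are slow.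

Step 6
Reactants: 14 angelic acid, (2Z)-2-methylbut-2-enoic acid
Product: 15 (2Z)-2-methylbut-2-en-1-ol
Conditions: LiAlH4, Et2O, 0 °C
Reagents that add atoms: none
Why: Hydride reduction of the carboxylic acid leaves the trisubstituted Z-olefin untouched.

Step 7
Reactants: 15 (2Z)-2-methylbut-2-en-1-ol
Product: 16 (2Z)-2-methylbut-2-enal (angelaldehyde)
Conditions: MnO2, pentane/CH2Cl2, rt, dark; filtered and used at once as a solution
Reagents that add atoms: none
Why: MnO2 oxidises the allylic alcohol under neutral heterogeneous conditions, so the Z geometry is kept.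

Step 8
Reactants: 13 (4S,5R,7E)-4-hydroxy-2,8-dimethyl-5-(propan-2-yl)dodeca-1,7,11-trien-6-one; 16 (2Z)-2-methylbut-2-enal
Product: 18 (4S,5S,6S,7E)-6-hydroxy-2,8-dimethyl-5-(propan-2-yl)dodeca-1,7,11-trien-4-yl (2Z)-2-methylbut-2-enoate, via samarium-bound hemiacetal 17 (not isolated)
Conditions: SmI2 (0.3 equiv, pre-aged 10 min with 16), 16 (5 equiv), THF, −10 °C, dark
Reagents that add atoms: none
Why: Proposed new method: a redox-neutral Evans–Tishchenko angeloylation in which the Z-enal 16 is both hydride donor and acyl source: the trivalent samarium species formed from SmI2 and 16 binds the C8 hydroxyl, the derived hemiacetal 17 chelates the C6 ketone, and its formyl hydrogen is delivered intramolecularly through a chair-like bicyclic transition state to the face that gives the 6,8-anti relationship (new C6 stereocentre, S by CIP here, R in the target), while the hemiacetal carbon collapses directly to the C8 angelate; no acyl-onium, ketene or dienolate species is formed, so the Z geometry should survive, the six-membered hydride transfer enforces 1,2-reduction of the enone, and the closest known reaction type is the samarium-catalysed Evans–Tishchenko reduction of β-hydroxy ketones, so far run with saturated or aromatic aldehydes and not with an α-branched Z-enal or to install an angelate.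

Step 9
Reactants: 18 (4S,5S,6S,7E)-6-hydroxy-2,8-dimethyl-5-(propan-2-yl)dodeca-1,7,11-trien-4-yl (2Z)-2-methylbut-2-enoate
Product: 19 (4S,5S,6R)-6-[(2S,3S)-3-(but-3-en-1-yl)-3-methyloxiran-2-yl]-6-hydroxy-2-methyl-5-(propan-2-yl)hex-1-en-4-yl (2Z)-2-methylbut-2-enoate
Conditions: mCPBA (1.05 equiv), CH2Cl2, −20 °C
Reagents that add atoms: mCPBA (3-chloroperoxybenzoic acid), O=C(OO)c1cccc(Cl)c1
Why: In this hydroxyl-directed Prilezhaev (Henbest) epoxidation, A(1,3) strain with the C4 methyl holds H6 in the olefin plane, so the hydrogen-bonded peracid attacks the face bearing the C6 hydroxyl and gives the threo epoxy alcohol (C4 S, C5 S), while the trisubstituted hydroxyl-activated olefin outruns the 1,1-disubstituted, terminal and angelate olefins.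

Step 10
Reactants: 19 (4S,5S,6R)-6-[(2S,3S)-3-(but-3-en-1-yl)-3-methyloxiran-2-yl]-6-hydroxy-2-methyl-5-(propan-2-yl)hex-1-en-4-yl (2Z)-2-methylbut-2-enoate
Product: 20 (4S,5R,6R)-6-acetoxy-6-[(2S,3S)-3-(but-3-en-1-yl)-3-methyloxiran-2-yl]-2-methyl-5-(propan-2-yl)hex-1-en-4-yl (2Z)-2-methylbut-2-enoate
Conditions: Ac2O, pyridine, DMAP (cat.), CH2Cl2, 0 °C to rt
Reagents that add atoms: acetic anhydride, CC(=O)OC(C)=O
Why: DMAP-catalysed acetylation of the only free hydroxyl is mild enough for the oxirane and the angelate and changes no stereocentre.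

Step 11
Reactants: 20 (4S,5R,6R)-6-acetoxy-6-[(2S,3S)-3-(but-3-en-1-yl)-3-methyloxiran-2-yl]-2-methyl-5-(propan-2-yl)hex-1-en-4-yl (2Z)-2-methylbut-2-enoate
Product: 21 (1(10)Z,4S,5S,6R,7R,8S)-6-acetoxy-4,5-epoxygermacr-1(10)-en-8-yl (2Z)-2-methylbut-2-enoate
Conditions: second-generation Hoveyda–Grubbs catalyst, (H2IMes)Cl2Ru=CH(C6H4-2-O-i-Pr) (10 mol %), 1,4-benzoquinone (20 mol %), toluene (1 mM), 80 °C, Ar sparge
Reagents that add atoms: none
Why: In the ring-closing metathesis ruthenium loads on the terminal vinyl group and closes onto the methallyl group, ring strain makes the Z-trisubstituted cyclodecene the thermodynamic product, the trisubstituted electron-poor angelate olefin is inert, and the C4=C5 olefin that could have given a cyclohexene is already an oxirane.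

Step 12
Reactants: 21 (1(10)Z,4S,5S,6R,7R,8S)-6-acetoxy-4,5-epoxygermacr-1(10)-en-8-yl (2Z)-2-methylbut-2-enoate
Product: 22 (1R,4S,5S,6R,7R,8S,10S)-6-acetoxy-1,10:4,5-diepoxygermacran-8-yl (2Z)-2-methylbut-2-enoate (CNP0158257.1)
Conditions: D-fructose-derived Shi ketone (0.3 equiv), Oxone (2KHSO5·KHSO4·K2SO4), K2CO3, Bu4NHSO4 (cat.), MeCN/dimethoxymethane/aq. Na2B4O7 buffer (pH 10.5), 0 °C
Reagents that add atoms: Oxone (active component KHSO5), [K+].[O-]S(=O)(=O)OO
Why: In the Shi asymmetric epoxidation the chiral dioxirane attacks only the electron-rich ring olefin through the spiro transition state with the facial sense that gives (R,R)-epoxides from trans-olefins, which for the CH3/C2 trans pair of this trisubstituted olefin translates into (1R,10S), and the concerted syn addition to the Z-olefin makes the oxirane cis.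

## Compound list
1 | 3-methylbut-3-en-1-ol | C=C(C)CCO | starting material
2 | 3-methylbut-3-enal | C=C(C)CC=O | intermediate
3 | (4R)-4-benzyl-3-(3-methylbutanoyl)-1,3-oxazolidin-2-one | CC(C)CC(=O)N1[C@H](Cc2ccccc2)COC1=O | starting material
4 | dibutylboron Z-enolate of 3 | CC(C)/C=C(\OB(CCCC)CCCC)N1[C@H](Cc2ccccc2)COC1=O | intermediate
5 | dibutylboron aldolate of 6 | C=C(C)C[C@H](OB(CCCC)CCCC)[C@@H](C(C)C)C(=O)N1[C@H](Cc2ccccc2)COC1=O | intermediate
6 | (4R)-4-benzyl-3-[(2R,3S)-3-hydroxy-5-methyl-2-(propan-2-yl)hex-5-enoyl]-1,3-oxazolidin-2-one | C=C(C)C[C@H](O)[C@@H](C(C)C)C(=O)N1[C@H](Cc2ccccc2)COC1=O | intermediate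
7 | (2R,3S)-3-hydroxy-N-methoxy-N,5-dimethyl-2-(propan-2-yl)hex-5-enamide | C=C(C)C[C@H](O)[C@@H](C(C)C)C(=O)N(C)OC | intermediate
8 | hex-1-en-5-yne | C=CCCC#C | starting material
9 | (E)-dimethyl(2-methylhexa-1,5-dien-1-yl)alane | C=CCC/C(C)=C/[Al](C)C | intermediate
10 | (1E)-1-iodo-2-methylhexa-1,5-diene | C=CCC/C(C)=C/I | intermediate
11 | (1E)-(2-methylhexa-1,5-dien-1-yl)lithium | C=CCC/C(C)=C/[Li] | intermediate
12 | chloromagnesium alkoxide of 7 | C=C(C)C[C@H](O[Mg]Cl)[C@@H](C(C)C)C(=O)N(C)OC | intermediate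
13 | (4S,5R,7E)-4-hydroxy-2,8-dimethyl-5-(propan-2-yl)dodeca-1,7,11-trien-6-one | C=C(C)C[C@H](O)[C@@H](C(C)C)C(=O)/C=C(\C)CCC=C | intermediate
14 | angelic acid, (2Z)-2-methylbut-2-enoic acid | C/C=C(/C)C(=O)O | starting material
15 | (2Z)-2-methylbut-2-en-1-ol | C/C=C(/C)CO | intermediate
16 | (2Z)-2-methylbut-2-enal (angelaldehyde) | C/C=C(/C)C=O | intermediate
17 | C8-O-hemiacetal of 13 with 16, samarium-bound, drawn neutral, hemiacetal carbon undefined | C=C(C)C[C@H](OC(O)/C(C)=C\C)[C@@H](C(C)C)C(=O)/C=C(\C)CCC=C | intermediate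
18 | (4S,5S,6S,7E)-6-hydroxy-2,8-dimethyl-5-(propan-2-yl)dodeca-1,7,11-trien-4-yl (2Z)-2-methylbut-2-enoate | C=C(C)C[C@H](OC(=O)/C(C)=C\C)[C@@H](C(C)C)[C@@H](O)/C=C(\C)CCC=C | intermediate
19 | (4S,5S,6R)-6-[(2S,3S)-3-(but-3-en-1-yl)-3-methyloxiran-2-yl]-6-hydroxy-2-methyl-5-(propan-2-yl)hex-1-en-4-yl (2Z)-2-methylbut-2-enoate | C=C(C)C[C@H](OC(=O)/C(C)=C\C)[C@@H](C(C)C)[C@@H](O)[C@@H]1O[C@@]1(C)CCC=C | intermediate
20 | (4S,5R,6R)-6-acetoxy-6-[(2S,3S)-3-(but-3-en-1-yl)-3-methyloxiran-2-yl]-2-methyl-5-(propan-2-yl)hex-1-en-4-yl (2Z)-2-methylbut-2-enoate | C=C(C)C[C@H](OC(=O)/C(C)=C\C)[C@@H](C(C)C)[C@@H](OC(C)=O)[C@@H]1O[C@@]1(C)CCC=C | intermediate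
21 | (1(10)Z,4S,5S,6R,7R,8S)-6-acetoxy-4,5-epoxygermacr-1(10)-en-8-yl (2Z)-2-methylbut-2-enoate (ten-membered ring, Z C1=C10, trans C4–C5 oxirane) | C/C=C(/C)C(=O)O[C@H]1C/C(C)=C\CC[C@]2(C)O[C@H]2[C@H](OC(C)=O)[C@@H]1C(C)C | intermediate
22 | (1R,4S,5S,6R,7R,8S,10S)-6-acetoxy-1,10:4,5-diepoxygermacran-8-yl (2Z)-2-methylbut-2-enoate (CNP0158257.1) | C/C=C(/C)C(=O)O[C@H]1C[C@]2(C)O[C@@H]2CC[C@]2(C)O[C@H]2[C@H](OC(C)=O)[C@@H]1C(C)C | target

## Step count and risks
Total step count: 12. Longest linear sequence: 9 steps (1 → 2 → 6 → 7 → 13 → 18 → 19 → 20 → 21 → 22).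

**Step 8 (the proposed new step).** Several things could go wrong:
- The hindered, conjugated enal may form too little hemiacetal.
- The samarium Lewis acid may isomerise 16 to tiglaldehyde.
- The isopropyl group is axial in the transition state.
- The C8 hydroxyl could add in oxa-Michael fashion to C4.

The fallback uses only known chemistry. It sets out from 13 and comes back to the route at 18.
- The standard Evans–Tishchenko reduction with 4-nitrobenzaldehyde and catalytic SmI2 gives the 8-O-(4-nitrobenzoyl) 6,8-anti-diol monoester F1.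
- TESCl and imidazole convert it into the 6-O-triethylsilyl 8-(4-nitrobenzoate) F2.
- K2CO3 in MeOH frees the 6-O-triethylsilyl 8-alcohol F3.
- The Yamaguchi mixed anhydride of 14 (2,4,6-trichlorobenzoyl chloride, Et3N, toluene, 80 °C) gives the 6-O-triethylsilyl 8-angelate F4.
- HF·pyridine then delivers 18.

**Step 11.** Closing a ten-membered carbocycle onto a 1,1-disubstituted olefin competes with dimerisation. The oxirane and ester oxygens can also chelate ruthenium.

The fallback moves ring closure ahead of the C6, C4 and C5 stereocentres. It sets out from 13 and comes back at 21.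
- Metathesis of 13 is helped by the O–H···O=C hydrogen-bonded turn, and its conjugated C4=C5 bond is inert to ruthenium. It gives the macrocyclic hydroxy dienone F5.
- The step 8 procedure applied to it gives the macrocyclic 6-hydroxy 8-angelate F6.
- VO(acac)2/t-BuOOH epoxidises only the allylic-alcohol olefin. Attack comes from the periphery on the A(1,3)-minimised conformer and gives the macrocyclic threo epoxy alcohol F7.
- Acetylation as in step 10 gives 21.

**Step 12.** The conformational bias of the ring may expose the α-face of C1=C10 and override the catalyst.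

The fallback turns that bias to advantage by anti-addition and closure. It sets out from 21 and comes back at 22.
- NBS in aqueous dimethoxyethane at 0 °C places bromonium on the exposed face. Water opens it at the tertiary C10 from the opposite face and gives the 1-bromo-10-hydroxy bromohydrin F8.
- DBU in CH2Cl2 closes the C10 oxygen onto C1 with inversion to give 22.

## Further compounds
F1 | step 8 | 8-O-(4-nitrobenzoyl) 6,8-anti-diol monoester, (4S,5S,6S,7E)-6-hydroxy-2,8-dimethyl-5-(propan-2-yl)dodeca-1,7,11-trien-4-yl 4-nitrobenzoate | C=C(C)C[C@H](OC(=O)c1ccc(cc1)[N+](=O)[O-])[C@@H](C(C)C)[C@@H](O)/C=C(\C)CCC=C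
F2 | step 8 | 6-O-triethylsilyl 8-(4-nitrobenzoate), configuration as in F1 | C=C(C)C[C@H](OC(=O)c1ccc(cc1)[N+](=O)[O-])[C@@H](C(C)C)[C@@H](O[Si](CC)(CC)CC)/C=C(\C)CCC=C
F3 | step 8 | 6-O-triethylsilyl 8-alcohol, configuration as in F1 | C=C(C)C[C@H](O)[C@@H](C(C)C)[C@@H](O[Si](CC)(CC)CC)/C=C(\C)CCC=C
F4 | step 8 | 6-O-triethylsilyl 8-angelate, configuration as in 18 | C=C(C)C[C@H](OC(=O)/C(C)=C\C)[C@@H](C(C)C)[C@@H](O[Si](CC)(CC)CC)/C=C(\C)CCC=C
F5 | step 11 | macrocyclic hydroxy dienone, (1(10)Z,4E,7R,8S)-8-hydroxygermacra-1(10),4-dien-6-one | O[C@H]1C/C(C)=C\CC/C(C)=C/C(=O)[C@@H]1C(C)C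
F6 | step 11 | macrocyclic 6-hydroxy 8-angelate, (1(10)Z,4E,6S,7S,8S)-6-hydroxygermacra-1(10),4-dien-8-yl (2Z)-2-methylbut-2-enoate | C/C=C(/C)C(=O)O[C@H]1C/C(C)=C\CC/C(C)=C/[C@H](O)[C@@H]1C(C)C
F7 | step 11 | macrocyclic threo epoxy alcohol, (1(10)Z,4S,5S,6R,7S,8S)-4,5-epoxy-6-hydroxygermacr-1(10)-en-8-yl (2Z)-2-methylbut-2-enoate | C/C=C(/C)C(=O)O[C@H]1C/C(C)=C\CC[C@]2(C)O[C@H]2[C@H](O)[C@@H]1C(C)C
F8 | step 12 | 1-bromo-10-hydroxy bromohydrin, (1S,4S,5S,6R,7R,8S,10S)-6-acetoxy-1-bromo-4,5-epoxy-10-hydroxygermacran-8-yl (2Z)-2-methylbut-2-enoate | C/C=C(/C)C(=O)O[C@H]1C[C@](C)(O)[C@@H](Br)CC[C@]2(C)O[C@H]2[C@H](OC(C)=O)[C@@H]1C(C)C
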